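Amounts were what I had: two earlier flasks with the same racemic charge, differing in free catalyst and read at the same times.

in all of them: left-handed substrate 0.50 M; right-handed substrate 0.50 M; gas 200 mM (held)

| charge | free catalyst | remark | time |
|---|---|---|---|
| beta | 6.1 mol% | run made earlier |  |
| theta | 34 mol% | run made earlier |  |
| blue | 6 mol% |  | 6.0 h |
| red | 12 mol% |  | 6.0 h |
| teal | 30 mol% |  | 6.0 h |
| ochre | 10 mol% |  | 6.0 h |
| amber | 5 mol% |  | 6.0 h |
| green | 20 mol% |  | 6.0 h |

| beta: time / h | beta: left-handed product / % | theta: time / h | theta: left-handed product / % |
|---|---|---|---|
| 0.417 | 0 | 0.417 | 3 |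
| 1.00 | 3 | 1.00 | 5 |
| 2.00 | 3 | 2.00 | 13 |
| 3.00 | 8 | 3.00 | 19 |
| 4.00 | 9 | 4.00 | 23 |

(each reading ± 1.5 percentage points)

- free catalyst is single-handed; left-handed substrate and right-handed substrate are mirror images of each other, charged as a racemate, each of them at the stated concentration
- at the start none of reagent is dissolved
- the numbers in the tables scatter by 1.5 percentage points (one standard deviation)
- steps thought possible: free catalyst + left-handed substrate <-> catalyst intermediate A; free catalyst + right-handed substrate <-> catalyst intermediate B; reagent + catalyst intermediate A -> free catalyst + left-handed product; reagent + catalyst intermediate B -> free catalyst + right-handed product; gas <-> reagent; 2 reagent -> self-condensation product; left-handed product <-> right-handed product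

- ranking by amount of left-handed product, in percent of the left-handed substrate and right-handed substrate together charged, from high to low, at 6.0 h (blue / red / teal / ochre / amber / green)
- the amount of left-handed product, in percent of the left-handed substrate and right-handed substrate together charged of the flask you put first, at 6.0 h
- the amount of left-handed product, in percent of the left-handed substrate and right-handed substrate together charged of the flask you put last, at 6.0 h

I took two rates, each the last reading of a run divided by its time, as a share of the charge per hour:

r_b = 9 % / 4.00 h = 0.0225 h⁻¹

r_t = 23 % / 4.00 h = 0.0575 h⁻¹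

The theta run had 5.57 times the catalyst of the beta run but 2.56 times the rate, and this rate factor is smaller than the loading factor. I let it follow a power of the loading C, the apparent order in catalyst, which carries the scatter of the readings:

n = ln(r_t/r_b) / ln(C_t/C_b) = 0.546

Since n is above zero, I ranked the flasks by loading. My quantity is r_T, the steady rate of left-handed product in teal, scaled from the theta run, with r_A scaled likewise from the beta run for amber:

r_T = r_t (C_teal/C_t)^n = 0.0537 h⁻¹

r_A = r_b (C_amber/C_b)^n = 0.0202 h⁻¹

Over 6.0 h these gave me 32.2 % for teal and 12.1 % for amber. Teal's figure stays below the 50.0 % that the left-handed substrate charged can yield.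

The forecast gave the same order, teal > green > red > ochre > blue > amber, with lower figures of 29 % and 10.5 %, holding that “More catalyst should still help, but with diminishing returns”.

The flasks came out as teal > green > red > ochre > blue > amber, with teal at 33.9 % and amber at 15.1 %. In teal, half of the turnover to left-handed product was done by 3.01 h, half of the way to 6.0 h. My r_T fell 1.7 percentage points short of teal's amount, and r_A fell 3 points short of amber's.

    free catalyst + left-handed substrate ⇌ catalyst intermediate A (K = 20.0 M⁻¹, k = 0.190 M⁻¹ min⁻¹)
    free catalyst + right-handed substrate ⇌ catalyst intermediate B (K = 1.00 M⁻¹, k = 7.70 M⁻¹ min⁻¹)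
    reagent + catalyst intermediate A → free catalyst + left-handed product (k = 0.430 M⁻¹ min⁻¹)
    reagent + catalyst intermediate B → free catalyst + right-handed product (k = 0.0600 M⁻¹ min⁻¹)
    gas ⇌ reagent, rate k5*(csat - [reagent]) (kL = 0.00660 min⁻¹)
    2 reagent → self-condensation product (k = 0.00700 M⁻¹ min⁻¹)
    left-handed product ⇌ right-handed product (k = 2.80 × 10⁻⁴ min⁻¹)

For teal left until 1.5 h, r_T gives 8.05 %. That flask held 7.82 %.

The earlier runs and the new flask stem from a simulated flask with made-up constants, noise included.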